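**Strategy.** Ring B (O1, C2, C3, C3a, C7a) is a γ-butyrolactone in disguise. O1 and C2 come from a protected protocatechualdehyde; C3, C3a and C7a are the β-, α- and carbonyl carbons of an enal that already carries ring C. One carbene-catalysed homoenolate [3+2] annulation forms C2–C3 and O1–C7a, closes the lactone and fixes the cis relationship at C2/C3 while ring A is still absent. Its precursor is the E-enal bearing the SEM-protected ring C pyranone at the β-carbon, paired with 3,4-bis(silyloxy)benzaldehyde. The fused pyranone (ring A) is added afterwards at C7a and C3a by carboxylation, enol triflation, alkynylation and gold-catalysed lactonisation, under conditions that leave both stereocentres alone.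

Key step: step 6

Remark: the SMILES is read as the cis-(2R,3S) isomer; ring A is the fused 2-pyranone (C3a, C4, O5, C6, C7, C7a), ring B the dihydrofuran (O1, C2, C3, C3a, C7a), ring C the pendant 4-hydroxy-2-pyranone; TBS = tert-butyldimethylsilyl, SEM = 2-(trimethylsilyl)ethoxymethyl.

Step 1
Reactants: 1 4-hydroxy-6-methyl-2H-pyran-2-one
Product: 2 6-methyl-4-{[2-(trimethylsilyl)ethoxy]methoxy}-2H-pyran-2-one
Conditions: SEMCl, iPr2NEt, CH2Cl2, 0 °C → rt
Reagents that add atoms: 2-(trimethylsilyl)ethoxymethyl chloride, C[Si](C)(C)CCOCCl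
Why: Williamson-type O-alkylation of the vinylogous acid with a hard α-chloro ether is expected mainly at O4; the SEM acylal is chosen because it tolerates amide bases, palladium and gold yet is cleaved by HF together with the aryl silyl ethers, so the final unmasking needs neither base nor strong acid.

Step 2
Reactants: 2 6-methyl-4-(SEM-oxy)-2H-pyran-2-one
Product: 3 2-oxo-4-(SEM-oxy)-2H-pyran-6-carbaldehyde
Conditions: SeO2, 4 Å MS, 1,4-dioxane, 110–120 °C (sealed tube)
Reagents that add atoms: selenium dioxide, O=[Se]=O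
Why: Riley oxidation of the 6-methyl group, activated through the ring dienoate, is established for 4-alkoxy-6-methyl-2-pyranones and stops at the aldehyde; the sieves take up the water formed so that selenous acid should not hydrolyse the acylal.

Step 3
Reactants: 3 2-oxo-4-(SEM-oxy)-2H-pyran-6-carbaldehyde; 4 (triphenylphosphoranylidene)acetaldehyde
Product: 5 (2E)-3-[2-oxo-4-(SEM-oxy)-2H-pyran-6-yl]prop-2-enal
Conditions: 4 (1.05 equiv), CH2Cl2, rt
Reagents that add atoms: none
Why: Wittig olefination with the formyl-stabilised ylide should give the E-enal, and one equivalent of ylide on the more electrophilic heteroaryl aldehyde limits a second homologation of the product.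

Step 4
Reactants: 6 3,4-dihydroxybenzaldehyde
Product: 7 3,4-bis(tert-butyldimethylsilyloxy)benzaldehyde
Conditions: TBSCl, imidazole, DMF, rt
Reagents that add atoms: tert-butyldimethylsilyl chloride, CC(C)(C)[Si](C)(C)Cl
Why: Imidazole-promoted silylation of both phenols is routine; aryl TBS ethers withstand amide bases, palladium, copper and gold and are removed at the end by HF.

Step 5
Reactants: 7 3,4-bis(TBS-oxy)benzaldehyde
Product: 8 4-ethynyl-1,2-bis(tert-butyldimethylsilyloxy)benzene
Conditions: Me3SiCHN2, LiN(iPr)2, THF, −78 °C → rt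
Reagents that add atoms: trimethylsilyldiazomethane, C[Si](C)(C)C=[N+]=[N-]
Why: Colvin rearrangement: the lithiated diazo compound adds to the aldehyde, Peterson-type loss of lithium trimethylsilanolate and then N2 gives an alkylidene carbene whose 1,2-hydrogen shift delivers the terminal alkyne, and the absence of protic base spares the aryl silyl ethers.

Step 6
Reactants: 5 (2E)-3-[2-oxo-4-(SEM-oxy)-2H-pyran-6-yl]prop-2-enal; 7 3,4-bis(TBS-oxy)benzaldehyde
Product: 9 (4S,5R)-5-[3,4-bis(TBS-oxy)phenyl]-4-[2-oxo-4-(SEM-oxy)-2H-pyran-6-yl]oxolan-2-one (cis γ-butyrolactone)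
Conditions: cis-2-(2,4,6-trimethylphenyl)-5a,10b-dihydro-4H,6H-indeno[2,1-b][1,2,4]triazolo[4,3-d][1,4]oxazin-2-ium chloride (12 mol%, enantiomer giving the (4S,5R) lactone), DBU (10 mol%), Ti(OiPr)4 (20 mol%), CH2Cl2, rt; 7 (3 equiv), 5 added slowly
Reagents that add atoms: none
Why: The carbene adds to the formyl group of 5 and proton transfer gives the conjugated hydroxy-enamine (homoenolate equivalent), whose β-carbon (C3) attacks the titanium-activated carbonyl carbon of 7 (C2); the resulting alkoxide (O1) then acylates the acyl azolium (C7a) and releases the carbene. The closest known reaction is the carbene-catalysed formal [3+2] homoenolate annulation of β-aryl enals with aryl aldehydes to cis-4,5-disubstituted γ-butyrolactones, including its Ti(OiPr)4-assisted form. The lactone that becomes ring B closes by 5-exo-trig O-acylation. C3 is set by the face of the homoenolate that the indane backbone of the triazolylidene leaves open, and C2 by the compact titanium-bridged addition that places the aryl and pyranonyl groups cis; both enantiomers of the salt are equally accessible, and the one used is chosen so that 9 is formed. The step needs cross- rather than self-annulation and C–C bond formation rather than β-protonation, which a three-fold excess of the non-enolisable aldehyde 7, slow addition of 5, Lewis-acid activation of the electron-rich aldehyde and an alcohol-free medium should secure, while keeping DBU below the azolium loading spares the base-labile H-3/acyloxy array of 9.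

Step 7
Reactants: 9 cis γ-butyrolactone
Product: 11 tert-butyl (4S,5R)-5-[3,4-bis(TBS-oxy)phenyl]-2-oxo-4-[2-oxo-4-(SEM-oxy)-2H-pyran-6-yl]oxolane-3-carboxylate (mixture of C3 epimers), via lithium enolate 10 (not isolated)
Conditions: 9 added to LiN(SiMe3)2 (2.1 equiv), THF, −78 °C; Boc2O, −78 °C; AcOH quench at −78 °C
Reagents that add atoms: di-tert-butyl dicarbonate, CC(C)(C)OC(=O)OC(=O)OC(C)(C)C
Why: Claisen-type C-acylation of a lactone lithium enolate: the weak, hindered amide is directed to the lactone α-CH2 by lithium–carbonyl coordination, inverse addition keeps neutral 9 away from enolate, and once the enolate (later the malonate anion) exists the neighbouring H-3 can no longer be removed, so both ring B stereocentres are retained while the new α-centre is irrelevant because it becomes sp2 in step 8.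

Step 8
Reactants: 11 α-tert-butoxycarbonyl lactone
Product: 13 tert-butyl (4S,5R)-5-[3,4-bis(TBS-oxy)phenyl]-4-[2-oxo-4-(SEM-oxy)-2H-pyran-6-yl]-2-(trifluoromethanesulfonyloxy)-4,5-dihydrofuran-3-carboxylate, via sodium enolate 12 (not isolated)
Conditions: NaH (1.05 equiv), CH2Cl2, 0 °C; Tf2O, −78 → 0 °C
Reagents that add atoms: trifluoromethanesulfonic anhydride, O=S(=O)(OS(=O)(=O)C(F)(F)F)C(F)(F)F
Why: Proposed new method: O-sulfonylation of the sodium enolate of an α-alkoxycarbonyl lactone is expected at the lactone oxygen because the lactone carbonyl (locked E-ester geometry) carries more of the enolate charge and is less shielded than the tert-butyl ester carbonyl, and because the endocyclic push–pull alkene O1–C7a=C3a–CO2tBu is the more stable ketene acetal; the closest known reactions are the enol triflation of β-keto ester enolates to β-trifloxy acrylates and the formation of cyclic ketene acetal triflates and phosphates from lactone enolates.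

Step 9
Reactants: 13 enol triflate; 8 4-ethynyl-1,2-bis(TBS-oxy)benzene
Product: 14 tert-butyl (4S,5R)-5-[3,4-bis(TBS-oxy)phenyl]-2-{[3,4-bis(TBS-oxy)phenyl]ethynyl}-4-[2-oxo-4-(SEM-oxy)-2H-pyran-6-yl]-4,5-dihydrofuran-3-carboxylate
Conditions: PdCl2(PPh3)2 (5 mol%), CuI (10 mol%), Et3N, THF, rt (degassed)
Reagents that add atoms: none
Why: Sonogashira coupling: β-trifloxy acrylates add oxidatively to zerovalent palladium at room temperature, the tertiary amine cannot displace the triflate by addition–elimination, and no stereocentre takes part.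

Step 10
Reactants: 14 enyne tert-butyl ester
Product: 15 (2R,3S)-2,6-bis[3,4-bis(TBS-oxy)phenyl]-3-[2-oxo-4-(SEM-oxy)-2H-pyran-6-yl]-2,3-dihydro-4H-furo[3,2-c]pyran-4-one
Conditions: (Ph3P)AuNTf2 (5 mol%), CH2Cl2, rt
Reagents that add atoms: none
Why: Gold-catalysed cycloisomerisation of a (Z)-2-en-4-ynoic tert-butyl ester: the ester carbonyl oxygen attacks the gold-activated alkyne 6-endo-dig at the aryl-bearing carbon (the electrophilic δ-position of the enynoate, further stabilised by the electron-rich aryl group), isobutene is lost and protodeauration gives the 2-pyranone ring A.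

Step 11
Reactants: 15 fully protected target
Product: 16 (2R,3S)-2,6-bis(3,4-dihydroxyphenyl)-3-(4-hydroxy-2-oxo-2H-pyran-6-yl)-2,3-dihydro-4H-furo[3,2-c]pyran-4-one (CNP0224684.1)
Conditions: 48% aq. HF, MeCN, 0 °C → rt (degassed)
Reagents that add atoms: none
Why: Global deprotection: HF cleaves the four aryl silyl ethers and fragments the SEM acylal at O4 of ring C, and because the medium is only mildly acidic and free of base, neither E1cB opening of ring B through H-3 nor ionisation or quinone methide formation at the benzylic C2–O1 bond should erode the cis arrangement.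

**Compound list**

1 | 4-hydroxy-6-methyl-2H-pyran-2-one | Cc1cc(O)cc(=O)o1 | starting material
2 | 6-methyl-4-{[2-(trimethylsilyl)ethoxy]methoxy}-2H-pyran-2-one | Cc1cc(OCOCC[Si](C)(C)C)cc(=O)o1 | intermediate
3 | 2-oxo-4-(SEM-oxy)-2H-pyran-6-carbaldehyde | O=Cc1cc(OCOCC[Si](C)(C)C)cc(=O)o1 | intermediate
4 | (triphenylphosphoranylidene)acetaldehyde | O=CC=P(c1ccccc1)(c1ccccc1)c1ccccc1 | starting material
5 | (2E)-3-[2-oxo-4-(SEM-oxy)-2H-pyran-6-yl]prop-2-enal | O=C/C=C/c1cc(OCOCC[Si](C)(C)C)cc(=O)o1 | intermediate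
6 | 3,4-dihydroxybenzaldehyde | O=Cc1ccc(O)c(O)c1 | starting material
7 | 3,4-bis(tert-butyldimethylsilyloxy)benzaldehyde | O=Cc1ccc(O[Si](C)(C)C(C)(C)C)c(O[Si](C)(C)C(C)(C)C)c1 | intermediate
8 | 4-ethynyl-1,2-bis(tert-butyldimethylsilyloxy)benzene | C#Cc1ccc(O[Si](C)(C)C(C)(C)C)c(O[Si](C)(C)C(C)(C)C)c1 | intermediate
9 | (4S,5R)-5-[3,4-bis(TBS-oxy)phenyl]-4-[2-oxo-4-(SEM-oxy)-2H-pyran-6-yl]oxolan-2-one | O=c1cc(OCOCC[Si](C)(C)C)cc([C@H]2CC(=O)O[C@H]2c2ccc(O[Si](C)(C)C(C)(C)C)c(O[Si](C)(C)C(C)(C)C)c2)o1 | intermediate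
10 | lithium enolate of 9 (lithium (4S,5R)-5-aryl-4-pyranonyl-4,5-dihydrofuran-2-olate) | O=c1cc(OCOCC[Si](C)(C)C)cc([C@H]2C=C([O-])O[C@H]2c2ccc(O[Si](C)(C)C(C)(C)C)c(O[Si](C)(C)C(C)(C)C)c2)o1.[Li+] | intermediate (not isolated)
11 | tert-butyl (4S,5R)-5-[3,4-bis(TBS-oxy)phenyl]-2-oxo-4-[2-oxo-4-(SEM-oxy)-2H-pyran-6-yl]oxolane-3-carboxylate, C3 epimers | O=c1cc(OCOCC[Si](C)(C)C)cc([C@H]2C(C(=O)OC(C)(C)C)C(=O)O[C@H]2c2ccc(O[Si](C)(C)C(C)(C)C)c(O[Si](C)(C)C(C)(C)C)c2)o1 | intermediate
12 | sodium enolate of 11 | O=c1cc(OCOCC[Si](C)(C)C)cc([C@H]2C(C(=O)OC(C)(C)C)=C([O-])O[C@H]2c2ccc(O[Si](C)(C)C(C)(C)C)c(O[Si](C)(C)C(C)(C)C)c2)o1.[Na+] | intermediate (not isolated)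
13 | tert-butyl (4S,5R)-5-[3,4-bis(TBS-oxy)phenyl]-4-[2-oxo-4-(SEM-oxy)-2H-pyran-6-yl]-2-(trifluoromethanesulfonyloxy)-4,5-dihydrofuran-3-carboxylate | O=c1cc(OCOCC[Si](C)(C)C)cc([C@H]2C(C(=O)OC(C)(C)C)=C(OS(=O)(=O)C(F)(F)F)O[C@H]2c2ccc(O[Si](C)(C)C(C)(C)C)c(O[Si](C)(C)C(C)(C)C)c2)o1 | intermediate
14 | tert-butyl (4S,5R)-5-[3,4-bis(TBS-oxy)phenyl]-2-{[3,4-bis(TBS-oxy)phenyl]ethynyl}-4-[2-oxo-4-(SEM-oxy)-2H-pyran-6-yl]-4,5-dihydrofuran-3-carboxylate | O=c1cc(OCOCC[Si](C)(C)C)cc([C@H]2C(C(=O)OC(C)(C)C)=C(C#Cc3ccc(O[Si](C)(C)C(C)(C)C)c(O[Si](C)(C)C(C)(C)C)c3)O[C@H]2c2ccc(O[Si](C)(C)C(C)(C)C)c(O[Si](C)(C)C(C)(C)C)c2)o1 | intermediate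
15 | (2R,3S)-2,6-bis[3,4-bis(TBS-oxy)phenyl]-3-[2-oxo-4-(SEM-oxy)-2H-pyran-6-yl]-2,3-dihydro-4H-furo[3,2-c]pyran-4-one | O=c1cc(OCOCC[Si](C)(C)C)cc([C@H]2c3c(cc(-c4ccc(O[Si](C)(C)C(C)(C)C)c(O[Si](C)(C)C(C)(C)C)c4)oc3=O)O[C@H]2c2ccc(O[Si](C)(C)C(C)(C)C)c(O[Si](C)(C)C(C)(C)C)c2)o1 | intermediate
16 | (2R,3S)-2,6-bis(3,4-dihydroxyphenyl)-3-(4-hydroxy-2-oxo-2H-pyran-6-yl)-2,3-dihydro-4H-furo[3,2-c]pyran-4-one | O=c1cc(O)cc([C@H]2c3c(cc(-c4ccc(O)c(O)c4)oc3=O)O[C@H]2c2ccc(O)c(O)c2)o1 | target

**Totals.** 11 steps in all. Longest linear sequence: 9 steps (1 → 2 → 3 → 5 → 9 → 11 → 13 → 14 → 15 → 16; steps 1–3 and 6–11).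

**Steps most likely to fail**

Step 8. Sulfonylation may take place at the ester oxygen, or the stabilised enolate may react sluggishly, so that the leaving group at C7a is not installed cleanly. The fallback reverses the order of bond formation and starts from the plain lactone 9, whose enolisation has only one possible regiochemistry. Lactone 9 is treated with KN(SiMe3)2 and diphenyl chlorophosphate (THF/HMPA, −78 °C) to give the cyclic ketene acetal diphenyl phosphate F1. F1 is coupled with alkyne 8 under Pd(PPh3)4/CuI/Et3N to the 2-alkynyl-4,5-dihydrofuran F2. The nucleophilic enol ether carbon C3a of F2 is acylated with trichloroacetyl chloride/pyridine (CH2Cl2, 0 °C) to the trichloromethyl ketone F3. Haloform-type cleavage of F3 with LiOtBu in tBuOH/THF then gives the tert-butyl ester 14, where the route is rejoined.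

Step 6. Facial selectivity of the homoenolate addition under the chiral carbene may be poor, or the chiral triazolylidene may turn over slowly with the electron-rich aldehyde. The fallback gives up catalyst control of absolute configuration. Enal 5 and aldehyde 7 are annulated with the more active achiral carbene from 1,3-dimesitylimidazolium chloride/DBU, with Ti(OiPr)4 kept for cis selectivity. This should give the racemic cis lactone, that is 9 together with its (4R,5S)-enantiomer F4. Preparative chromatography on a chiral stationary phase then supplies 9 and removes F4, and the route continues from 9.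

Step 7. The base may remove H-3, which is vinylogous to the ring C lactone, in competition with the lactone α-CH2; this would lead to epimerisation at C3 or E1cB opening of the lactone. The fallback masks ring C as its own anion during enolisation. The SEM acylal of 9 is cleaved with MgBr2·OEt2 (CH2Cl2, rt) to the free 4-hydroxypyranone lactone F5. With 3.1 equiv LiN(SiMe3)2 the lithium pyranone-4-olate forms first, and its charge makes H-3 non-acidic. The lactone enolate then forms and is C-acylated by 1.05 equiv Boc2O at −78 °C to the α-tert-butoxycarbonyl lactone with free ring C hydroxyl F6; the weakly nucleophilic olate should stay unacylated. SEMCl/iPr2NEt re-protects the far more acidic pyranone hydroxyl selectively and returns to 11.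

**Further compounds**

F1 | step 8 | diphenyl (4S,5R)-5-[3,4-bis(TBS-oxy)phenyl]-4-[2-oxo-4-(SEM-oxy)-2H-pyran-6-yl]-4,5-dihydrofuran-2-yl phosphate | O=c1cc(OCOCC[Si](C)(C)C)cc([C@H]2C=C(OP(=O)(Oc3ccccc3)Oc3ccccc3)O[C@H]2c2ccc(O[Si](C)(C)C(C)(C)C)c(O[Si](C)(C)C(C)(C)C)c2)o1
F2 | step 8 | (2R,3S)-2-[3,4-bis(TBS-oxy)phenyl]-5-{[3,4-bis(TBS-oxy)phenyl]ethynyl}-3-[2-oxo-4-(SEM-oxy)-2H-pyran-6-yl]-2,3-dihydrofuran | O=c1cc(OCOCC[Si](C)(C)C)cc([C@H]2C=C(C#Cc3ccc(O[Si](C)(C)C(C)(C)C)c(O[Si](C)(C)C(C)(C)C)c3)O[C@H]2c2ccc(O[Si](C)(C)C(C)(C)C)c(O[Si](C)(C)C(C)(C)C)c2)o1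
F3 | step 8 | 2,2,2-trichloro-1-{(4S,5R)-5-[3,4-bis(TBS-oxy)phenyl]-2-{[3,4-bis(TBS-oxy)phenyl]ethynyl}-4-[2-oxo-4-(SEM-oxy)-2H-pyran-6-yl]-4,5-dihydrofuran-3-yl}ethan-1-one | O=c1cc(OCOCC[Si](C)(C)C)cc([C@H]2C(C(=O)C(Cl)(Cl)Cl)=C(C#Cc3ccc(O[Si](C)(C)C(C)(C)C)c(O[Si](C)(C)C(C)(C)C)c3)O[C@H]2c2ccc(O[Si](C)(C)C(C)(C)C)c(O[Si](C)(C)C(C)(C)C)c2)o1
F4 | step 6 | (4R,5S)-5-[3,4-bis(TBS-oxy)phenyl]-4-[2-oxo-4-(SEM-oxy)-2H-pyran-6-yl]oxolan-2-one (enantiomer of 9) | O=c1cc(OCOCC[Si](C)(C)C)cc([C@@H]2CC(=O)O[C@@H]2c2ccc(O[Si](C)(C)C(C)(C)C)c(O[Si](C)(C)C(C)(C)C)c2)o1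
F5 | step 7 | (4S,5R)-5-[3,4-bis(TBS-oxy)phenyl]-4-(4-hydroxy-2-oxo-2H-pyran-6-yl)oxolan-2-one | O=c1cc(O)cc([C@H]2CC(=O)O[C@H]2c2ccc(O[Si](C)(C)C(C)(C)C)c(O[Si](C)(C)C(C)(C)C)c2)o1
F6 | step 7 | tert-butyl (4S,5R)-5-[3,4-bis(TBS-oxy)phenyl]-4-(4-hydroxy-2-oxo-2H-pyran-6-yl)-2-oxooxolane-3-carboxylate, C3 epimers | O=c1cc(O)cc([C@H]2C(C(=O)OC(C)(C)C)C(=O)O[C@H]2c2ccc(O[Si](C)(C)C(C)(C)C)c(O[Si](C)(C)C(C)(C)C)c2)o1
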